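(The readings stem from a simulated flask on assumed constants, and the scatter is random.)

1.05 is the figure to take over with this bench: the ligand load, c(added ligand)/c(free catalyst) as charged, here for alder and elm.

| setting | north-east | cedar | birch | alder | larch | elm |
|---|---|---|---|---|---|---|
| substrate | 0.88 M | 0.80 M | 2.5 M | 0.20 M | 0.80 M | 0.80 M |
| partner | 0.76 M | 0.400 M | 0.760 M | 3.00 M | 0.400 M | 0.760 M |
| free catalyst | 0.41 mM | 0.10 mM | 1.5 mM | 0.41 mM | 0.80 mM | 0.41 mM |
| added ligand | 0.43 mM | 0.43 mM | 0.43 mM | 0.43 mM | 0.20 mM | 0.43 mM |
| remark | run made earlier |  |  |  |  |  |
| time |  | 8.0 h | 8.0 h | 8.0 h | 8.0 h | 8.0 h |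

north-east run (percent of the substrate charged)

| time / h | product / % | substrate / % |
|---|---|---|
| 0.500 | 1.3 | 98.6 |
| 1.00 | 2.3 | 97.7 |
| 1.50 | 3.7 | 96.2 |
| 2.50 | 6.0 | 93.6 |
| 3.00 | 7.2 | 93.0 |

(readings scatter by 0.3 percentage points)

- no earlier run changes the charge of free catalyst; that part of a forecast is a guess
- no earlier run changes the charge of added ligand; that part of a forecast is a guess

- ranking by amount of product, in percent of the substrate charged, from high to low, at 8.0 h (cedar / birch / alder / larch / elm)
- the same order at 1.5 h (cedar / birch / alder / larch / elm)
- the amount of product, in percent of the substrate charged of the flask you put first, at 8.0 h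
- the amount of product, in percent of the substrate charged of the flask you put last, at 8.0 h

The north-east run, at the same load of 1.05, made product on a nearly straight line, 7.2% by 3.00 h, while substrate fell to 93.0%, so its rate reads as 0.0211 M/h. That shows you the catalyst works at this load, but it says nothing of other loads. What follows is therefore my guess: added ligand holds catalyst about one for one, and, with the other charges held, a lower load means a faster flask.

Larch has a load of 0.250 and birch 0.287, both lower than cedar's 4.30. If one partner goes per product, partner is the limiting reagent in both, with a ceiling of 50.0% in larch and 30.4% in birch. To reach its ceiling by 8.0 h, larch needs 0.0500 M/h, more than the 0.0412 M/h you get by scaling the north-east rate with the catalyst charge. I bet the low load covers that gap. So when you come back, expect larch above birch and elm, and cedar last. Do not top up the added ligand in larch: its low load is the test.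

The forecast says alder > birch > elm > larch > cedar at 8.0 h and alder > birch > elm > larch > cedar at 1.5 h, with 50% for its first flask and 2.5% for its last. Of larch it says “low ligand may hurt”, so we part on that flask.

The flasks give alder > larch > birch > elm > cedar at 8.0 h and larch > alder > birch > elm > cedar at 1.5 h, with 60.4% in alder and 1.66% in cedar. Larch stands at 50.0%, its partner down to 0.0839% of the charge. With one added ligand per catalyst, the load of 0.250 in larch caps idle complex at that fraction of the catalyst charge; at 8.00 h larch has 24.8% of its catalyst as idle complex, beside 74.3% as free catalyst.

    partner + free catalyst → catalyst intermediate A (k = 62.4 /M/min)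
    substrate + catalyst intermediate A → catalyst intermediate B (k = 7.62 /M/min)
    catalyst intermediate B → catalyst intermediate C (k = 10.5 /min)
    catalyst intermediate C → free catalyst + product (k = 9.14 /min)
    2 catalyst intermediate B ⇌ resting dimer (K = 612 /M, k = 34.4 /M/min)
    free catalyst + added ligand ⇌ idle complex, settled at all times (K = 2.30 × 10⁵ /M)

Take the neighbour of alder charged with 2.6 × 10⁻⁴ M of added ligand, its other charges held: its load is 0.634, lower than alder's 1.05, so the load points to more product than alder's 60.4%. The neighbour gives 65.0%.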